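**Strategy.** The route rests on cutting the most hindered bond of the target: C3, the methyl-bearing quaternary carbon of the cis-hydroazulene, to C4 of the oxolane. A hydrogen-atom-transfer-initiated radical conjugate addition joins the two halves there. Fe–H adds H to the 3-methylidene group of a cis-hydroazulen-4-one, which creates the C3 methyl group and a tertiary C3 radical that adds to (5S)-menthyloxybutenolide. One operation thus forms the C3–C4 bond and both flanking stereocentres. The precursor alkene comes from a Cu-catalysed asymmetric conjugate addition and an Au-catalysed Conia-ene ring closure. The butenolide is later hydroxymethylated and turned inside out into the acetoxy oxolane.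

Key step: step 7

Remark: locants follow decahydroazulene (C3 quaternary, C3a/C8a ring fusion, C4 carbonyl or methylidene, C8 gem-dimethyl) and oxolane (C3 side chain, C4 hydroazulene, C5 acetal); Az = (3R,3aS,8aR)-3,8,8-trimethyl-4-methylidenedecahydroazulen-3-yl; Men = (1S,2R,5S)-5-methyl-2-(propan-2-yl)cyclohexyl.
Remark: 6 and 11 are assumed to be purchasable (11 is otherwise two steps from furfural and (+)-menthol); acetals 16–21 are drawn as the 5-methoxy epimer trans to C4, but an anomeric mixture is acceptable because C5 is reset in step 14.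

Step 1
Reactants: 1 3-methylcyclohex-2-en-1-one
Product: 2 [(3,3-dimethylcyclohex-1-en-1-yl)oxy]trimethylsilane
Conditions: MeMgBr, CuBr·SMe2 (5 mol%), TMSCl, HMPA, THF, −78 °C; Et3N, pentane work-up
Reagents that add atoms: methylmagnesium bromide C[Mg]Br; chlorotrimethylsilane C[Si](C)(C)Cl
Why: TMSCl-accelerated copper-catalysed conjugate addition of a Grignard reagent builds the gem-dimethyl carbon and traps the enolate as the regiodefined silyl enol ether; no stereocentre is formed.

Step 2
Reactants: 2 [(3,3-dimethylcyclohex-1-en-1-yl)oxy]trimethylsilane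
Product: 3 [(5,5-dimethylbicyclo[4.1.0]heptan-1-yl)oxy]trimethylsilane (racemic)
Conditions: Et2Zn, CH2I2, Et2O, 0 °C → rt
Reagents that add atoms: diiodomethane ICI
Why: Simmons–Smith cyclopropanation (Furukawa variant) is fast on the electron-rich enol ether; the racemic stereocentres are destroyed in step 3.

Step 3
Reactants: 3 [(5,5-dimethylbicyclo[4.1.0]heptan-1-yl)oxy]trimethylsilane
Product: 5 4,4-dimethylcyclohept-2-en-1-one, via 3-chloro-4,4-dimethylcycloheptan-1-one 4 (not isolated)
Conditions: FeCl3, DMF, 0 °C → rt; then NaOAc, MeOH, reflux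
Reagents that add atoms: none
Why: FeCl3-mediated oxidative ring expansion of a siloxycyclopropane cleaves the internal cyclopropane bond to the ring-enlarged β-chloro ketone, and acetate eliminates HCl to the conjugated enone.

Step 4
Reactants: 5 4,4-dimethylcyclohept-2-en-1-one; 6 (4-bromobut-1-yn-1-yl)trimethylsilane
Product: 8 {[(3R)-4,4-dimethyl-3-[4-(trimethylsilyl)but-3-yn-1-yl]cyclohept-1-en-1-yl]oxy}tri(propan-2-yl)silane, via zinc enolate 7 (not isolated)
Conditions: 6, Mg, Et2O; ZnCl2 (0.5 equiv), dioxane, filter; Cu(OTf)2 (2 mol%), (S,R,R)-binaphthol-derived N,N-bis(1-phenylethyl)phosphoramidite (4 mol%), 5, PhMe, −30 °C; then TIPSOTf, −30 → 0 °C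
Reagents that add atoms: triisopropylsilyl trifluoromethanesulfonate CC(C)[Si](OS(=O)(=O)C(F)(F)F)(C(C)C)C(C)C
Why: Copper/phosphoramidite-catalysed asymmetric conjugate addition of a dialkylzinc to a cyclic enone sets C3 under ligand control (the ligand hand is to be matched to the (3R) product), and silylation of the zinc enolate fixes the enol ether on the side of the new stereocentre.

Step 5
Reactants: 8 {[(3R)-4,4-dimethyl-3-[4-(trimethylsilyl)but-3-yn-1-yl]cyclohept-1-en-1-yl]oxy}tri(propan-2-yl)silane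
Product: 9 {[(3R)-3-(but-3-yn-1-yl)-4,4-dimethylcyclohept-1-en-1-yl]oxy}tri(propan-2-yl)silane
Conditions: K2CO3 (cat.), MeOH/THF, 0 °C
Reagents that add atoms: none
Why: Base-catalysed methanolysis of the C(sp)–Si bond is much faster than cleavage of the hindered TIPS enol ether; no stereocentre is affected.

Step 6
Reactants: 9 {[(3R)-3-(but-3-yn-1-yl)-4,4-dimethylcyclohept-1-en-1-yl]oxy}tri(propan-2-yl)silane
Product: 10 (3aR,8aR)-8,8-dimethyl-3-methylidene-octahydroazulen-4(1H)-one
Conditions: Ph3PAuCl (5 mol%), AgBF4 (5 mol%), CH2Cl2/H2O (10:1), 40 °C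
Reagents that add atoms: none
Why: Gold(I)-catalysed Conia-ene-type carbocyclisation of the silyl enol ether onto the terminal alkyne (5-exo-dig, attack at the internal alkyne carbon) closes the cyclopentane; the three-atom tether reaches C2 of the enol ether only on its own face, which gives the cis ring fusion (H-3a cis to H-8a).

Step 7
Reactants: 10 (3aR,8aR)-8,8-dimethyl-3-methylidene-octahydroazulen-4(1H)-one; 11 (5S)-5-(Men-oxy)furan-2(5H)-one
Product: 12 (4R,5S)-5-(Men-oxy)-4-[(3S,3aR,8aR)-3,8,8-trimethyl-4-oxodecahydroazulen-3-yl]oxolan-2-one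
Conditions: Fe(acac)3 (0.5 equiv), PhSiH3 (2.5 equiv), 11 (3 equiv), EtOH/(CH2OH)2 (5:1), 60 °C
Reagents that add atoms: none
Why: An iron hydride formed from Fe(acac)3 and PhSiH3 transfers H• to the CH2 terminus of the 3-methylidene group (Markovnikov HAT), which makes that carbon the C3 methyl group and leaves a nucleophilic tertiary C3 radical; the radical adds to C4 of butenolide 11, and the α-lactone radical is reduced by Fe(II) and protonated by ethanol. The closest known reaction type is the iron-catalysed reductive coupling of unactivated alkenes with Michael acceptors (HAT-initiated Giese addition), which is established for building quaternary carbons from 1,1-disubstituted alkenes. No ring is closed: the step forms the C3–C4(lactone) bond that joins the two ring systems. The C3 stereocentre is controlled by the cis-fused bicycle, whose seven-membered ring (C3a–C4 bond) blocks the concave face so that the acceptor is taken up on the convex face, cis to H-3a; the lactone C4 stereocentre is controlled by the C5 menthyloxy group, anti to which the radical adds. The step needs chemoselective H-atom transfer to the electron-rich alkene of 10 rather than to 11 (secured by the polarity of the metal hydride and an excess of 11), Markovnikov regioselectivity (tertiary against primary radical), and the C4 ketone in place of the later methylidene so that only one alkene can accept H•.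

Step 8
Reactants: 12 (4R,5S)-5-(Men-oxy)-4-[(3S,3aR,8aR)-3,8,8-trimethyl-4-oxodecahydroazulen-3-yl]oxolan-2-one
Product: 13 (4R,5S)-4-Az-5-(Men-oxy)oxolan-2-one
Conditions: Zn, CH2Br2, TiCl4, THF/CH2Cl2, 0 °C → rt
Reagents that add atoms: dibromomethane BrCBr
Why: Takai–Lombardo methylenation is non-basic, so the enolisable ketone should be converted without epimerisation at C3a, and the reagent leaves lactones and acetals untouched; no new stereocentre.

Step 9
Reactants: 13 (4R,5S)-4-Az-5-(Men-oxy)oxolan-2-one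
Product: 15 (3R,4R,5S)-4-Az-3-(hydroxymethyl)-5-(Men-oxy)oxolan-2-one, via lithium enolate 14 (not isolated)
Conditions: LDA, THF, −78 °C; CH2O (gas, from paraformaldehyde), −78 → −40 °C; aq. NH4Cl
Reagents that add atoms: formaldehyde C=O
Why: Aldol addition of the lactone enolate to formaldehyde takes place anti to the very large C4 substituent, so the hydroxymethyl group is set trans to it; this is the arrangement that becomes the cis 3,4-relationship of the final oxolane.

Step 10
Reactants: 15 (3R,4R,5S)-4-Az-3-(hydroxymethyl)-5-(Men-oxy)oxolan-2-one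
Product: 17 methyl (3R,4R,5S)-4-Az-5-methoxyoxolane-3-carboxylate, via acetal acid 16 (not isolated)
Conditions: CSA (0.2 equiv), MeOH, 40 °C; concentrate; then TMSCHN2, PhMe/MeOH, 0 °C
Reagents that add atoms: methanol CO; (trimethylsilyl)diazomethane C[Si](C)(C)C=[N+]=[N-]
Why: Acid-catalysed acetal exchange: the γ-alkoxy lactone (pseudo-ester) ionises at C5 with loss of the carboxylate, the primary alcohol closes the cyclic acetal (5-exo attack on the oxocarbenium ion), methanol replaces menthol and TMSCHN2 esterifies the freed acid; no carbon stereocentre is enolisable under acid, so the C3/C4 relationship is carried over unchanged.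

Step 11
Reactants: 17 methyl (3R,4R,5S)-4-Az-5-methoxyoxolane-3-carboxylate
Product: 18 (3R,4R,5S)-4-Az-5-methoxyoxolane-3-carbaldehyde
Conditions: DIBAL-H (1.1 equiv), CH2Cl2, −78 °C; Rochelle salt
Reagents that add atoms: none
Why: DIBAL-H reduction of the ester stops at the aldehyde through the aluminium hemiacetal that is stable at −78 °C; the α-stereocentre is not enolised under these non-basic conditions.

Step 12
Reactants: 18 (3R,4R,5S)-4-Az-5-methoxyoxolane-3-carbaldehyde
Product: 19 (1R)-1-[(3R,4R,5S)-4-Az-5-methoxyoxolan-3-yl]-2,2,2-trichloroethan-1-ol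
Conditions: Cl3CCO2Na, Cl3CCO2H, DMF, 0 °C → rt
Reagents that add atoms: sodium trichloroacetate [Na+].[O-]C(=O)C(Cl)(Cl)Cl
Why: Decarboxylative generation of the trichloromethyl anion and its addition to the aldehyde (first stage of a Corey–Link/Jocic sequence) runs under near-neutral conditions; Felkin–Anh attack anti to the C3–C4 ring bond should give the (R)-carbinol.

Step 13
Reactants: 19 (1R)-1-[(3R,4R,5S)-4-Az-5-methoxyoxolan-3-yl]-2,2,2-trichloroethan-1-ol
Product: 21 methyl (2S)-2-[(3R,4R,5S)-4-Az-5-methoxyoxolan-3-yl]-2-hydroxyacetate, via hydroxy acid 20 (not isolated)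
Conditions: NaOH, DME/H2O, 0 °C → rt; 1 M HCl to pH 3; then TMSCHN2, PhMe/MeOH, 0 °C
Reagents that add atoms: sodium hydroxide [Na+].[OH-]; (trimethylsilyl)diazomethane C[Si](C)(C)C=[N+]=[N-]
Why: Jocic reaction: the alkoxide closes a gem-dichloroepoxide, which hydroxide opens by SN2 at the carbinol carbon, so the new hydroxyl arrives with inversion and the (S)-α-hydroxy acid results; TMSCHN2 then esterifies it.

Step 14
Reactants: 21 methyl (2S)-2-[(3R,4R,5S)-4-Az-5-methoxyoxolan-3-yl]-2-hydroxyacetate
Product: 23 methyl (2S)-2-(acetyloxy)-2-[(3R,4R,5R)-5-(acetyloxy)-4-Az-oxolan-3-yl]acetate, via lactol 22 (not isolated)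
Conditions: AcOH/THF/H2O (3:1:1), 45 °C; then Ac2O, pyridine, DMAP (cat.), CH2Cl2, 0 °C → rt
Reagents that add atoms: water O; acetic anhydride CC(=O)OC(C)=O
Why: Mild acid hydrolysis of the methyl acetal gives the lactol and DMAP-catalysed acetylation esterifies both hydroxyls; the lactol anomers equilibrate and the less hindered one is acylated, so the anomeric acetate should form trans to the bulky C4 substituent.

**Compound list**

1 | 3-methylcyclohex-2-en-1-one | CC1=CC(=O)CCC1 | starting material
2 | [(3,3-dimethylcyclohex-1-en-1-yl)oxy]trimethylsilane | CC1(C)CCCC(O[Si](C)(C)C)=C1 | intermediate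
3 | [(5,5-dimethylbicyclo[4.1.0]heptan-1-yl)oxy]trimethylsilane (racemic) | CC1(C)CCCC2(O[Si](C)(C)C)CC12 | intermediate
4 | 3-chloro-4,4-dimethylcycloheptan-1-one (racemic, not isolated) | CC1(C)CCCC(=O)CC1Cl | intermediate
5 | 4,4-dimethylcyclohept-2-en-1-one | CC1(C)CCCC(=O)C=C1 | intermediate
6 | (4-bromobut-1-yn-1-yl)trimethylsilane | C[Si](C)(C)C#CCCBr | starting material
7 | [4-(trimethylsilyl)but-3-yn-1-yl]zinc (3R)-4,4-dimethyl-3-[4-(trimethylsilyl)but-3-yn-1-yl]cyclohept-1-en-1-olate (not isolated) | CC1(C)CCCC(O[Zn]CCC#C[Si](C)(C)C)=C[C@H]1CCC#C[Si](C)(C)C | intermediate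
8 | {[(3R)-4,4-dimethyl-3-[4-(trimethylsilyl)but-3-yn-1-yl]cyclohept-1-en-1-yl]oxy}tri(propan-2-yl)silane | CC1(C)CCCC(O[Si](C(C)C)(C(C)C)C(C)C)=C[C@H]1CCC#C[Si](C)(C)C | intermediate
9 | {[(3R)-3-(but-3-yn-1-yl)-4,4-dimethylcyclohept-1-en-1-yl]oxy}tri(propan-2-yl)silane | CC1(C)CCCC(O[Si](C(C)C)(C(C)C)C(C)C)=C[C@H]1CCC#C | intermediate
10 | (3aR,8aR)-8,8-dimethyl-3-methylidene-octahydroazulen-4(1H)-one | O=C1CCCC(C)(C)[C@@H]2CCC(=C)[C@H]12 | intermediate
11 | (5S)-5-{[(1S,2R,5S)-5-methyl-2-(propan-2-yl)cyclohexyl]oxy}furan-2(5H)-one | O=C1C=C[C@@H](O[C@H]2C[C@@H](C)CC[C@@H]2C(C)C)O1 | starting material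
12 | (4R,5S)-5-{[(1S,2R,5S)-5-methyl-2-(propan-2-yl)cyclohexyl]oxy}-4-[(3S,3aR,8aR)-3,8,8-trimethyl-4-oxodecahydroazulen-3-yl]oxolan-2-one | O=C1CCCC(C)(C)[C@@H]2CC[C@@](C)([C@H]3CC(=O)O[C@@H]3O[C@H]4C[C@@H](C)CC[C@@H]4C(C)C)[C@H]12 | intermediate
13 | (4R,5S)-5-{[(1S,2R,5S)-5-methyl-2-(propan-2-yl)cyclohexyl]oxy}-4-[(3R,3aS,8aR)-3,8,8-trimethyl-4-methylidenedecahydroazulen-3-yl]oxolan-2-one | C=C1CCCC(C)(C)[C@@H]2CC[C@@](C)([C@H]3CC(=O)O[C@@H]3O[C@H]4C[C@@H](C)CC[C@@H]4C(C)C)[C@H]12 | intermediate
14 | lithium enolate of 13 (not isolated) | C=C1CCCC(C)(C)[C@@H]2CC[C@@](C)([C@H]3C=C(O[Li])O[C@@H]3O[C@H]4C[C@@H](C)CC[C@@H]4C(C)C)[C@H]12 | intermediate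
15 | (3R,4R,5S)-3-(hydroxymethyl)-5-{[(1S,2R,5S)-5-methyl-2-(propan-2-yl)cyclohexyl]oxy}-4-[(3R,3aS,8aR)-3,8,8-trimethyl-4-methylidenedecahydroazulen-3-yl]oxolan-2-one | C=C1CCCC(C)(C)[C@@H]2CC[C@@](C)([C@H]3[C@H](CO)C(=O)O[C@@H]3O[C@H]4C[C@@H](C)CC[C@@H]4C(C)C)[C@H]12 | intermediate
16 | (3R,4R,5S)-5-methoxy-4-[(3R,3aS,8aR)-3,8,8-trimethyl-4-methylidenedecahydroazulen-3-yl]oxolane-3-carboxylic acid (not isolated) | C=C1CCCC(C)(C)[C@@H]2CC[C@@](C)([C@@H]3[C@@H](OC)OC[C@@H]3C(=O)O)[C@H]12 | intermediate
17 | methyl (3R,4R,5S)-5-methoxy-4-[(3R,3aS,8aR)-3,8,8-trimethyl-4-methylidenedecahydroazulen-3-yl]oxolane-3-carboxylate | C=C1CCCC(C)(C)[C@@H]2CC[C@@](C)([C@@H]3[C@@H](OC)OC[C@@H]3C(=O)OC)[C@H]12 | intermediate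
18 | (3R,4R,5S)-5-methoxy-4-[(3R,3aS,8aR)-3,8,8-trimethyl-4-methylidenedecahydroazulen-3-yl]oxolane-3-carbaldehyde | C=C1CCCC(C)(C)[C@@H]2CC[C@@](C)([C@@H]3[C@@H](OC)OC[C@@H]3C=O)[C@H]12 | intermediate
19 | (1R)-2,2,2-trichloro-1-{(3R,4R,5S)-5-methoxy-4-[(3R,3aS,8aR)-3,8,8-trimethyl-4-methylidenedecahydroazulen-3-yl]oxolan-3-yl}ethan-1-ol | C=C1CCCC(C)(C)[C@@H]2CC[C@@](C)([C@@H]3[C@@H](OC)OC[C@@H]3[C@@H](O)C(Cl)(Cl)Cl)[C@H]12 | intermediate
20 | (2S)-2-hydroxy-2-{(3R,4R,5S)-5-methoxy-4-[(3R,3aS,8aR)-3,8,8-trimethyl-4-methylidenedecahydroazulen-3-yl]oxolan-3-yl}acetic acid (not isolated) | C=C1CCCC(C)(C)[C@@H]2CC[C@@](C)([C@@H]3[C@@H](OC)OC[C@@H]3[C@H](O)C(=O)O)[C@H]12 | intermediate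
21 | methyl (2S)-2-hydroxy-2-{(3R,4R,5S)-5-methoxy-4-[(3R,3aS,8aR)-3,8,8-trimethyl-4-methylidenedecahydroazulen-3-yl]oxolan-3-yl}acetate | C=C1CCCC(C)(C)[C@@H]2CC[C@@](C)([C@@H]3[C@@H](OC)OC[C@@H]3[C@H](O)C(=O)OC)[C@H]12 | intermediate
22 | methyl (2S)-2-hydroxy-2-{(3R,4R)-5-hydroxy-4-[(3R,3aS,8aR)-3,8,8-trimethyl-4-methylidenedecahydroazulen-3-yl]oxolan-3-yl}acetate (anomeric mixture, not isolated) | C=C1CCCC(C)(C)[C@@H]2CC[C@@](C)([C@@H]3C(O)OC[C@@H]3[C@H](O)C(=O)OC)[C@H]12 | intermediate
23 | methyl (2S)-2-(acetyloxy)-2-{(3R,4R,5R)-5-(acetyloxy)-4-[(3R,3aS,8aR)-3,8,8-trimethyl-4-methylidenedecahydroazulen-3-yl]oxolan-3-yl}acetate (CNP0222222.1) | C=C1CCCC(C)(C)[C@@H]2CC[C@@](C)([C@@H]3[C@@H](OC(C)=O)OC[C@@H]3[C@H](OC(C)=O)C(=O)OC)[C@H]12 | target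

**Total step count:** 14. **Longest linear sequence:** 14 steps (1 → 23); 6 and 11 enter as purchased fragments.

**Steps most likely to fail**

Step 7 (key step). H-atom transfer may reduce or isomerise the alkene of 10 (in the worst case into conjugation with the ketone) faster than the hindered tertiary radical is captured by the β-substituted acceptor, and facial control at C3 could be eroded. The fallback makes the same radical by single-electron oxidation of an oxalate and installs the methylidene before the coupling. It sets out from 10: Mukaiyama hydration (Mn(dpm)3, PhSiH3, O2) should give the tertiary alcohol (3aR,8aR)-3-hydroxy-3,8,8-trimethyloctahydroazulen-4(1H)-one F1, whose C3 configuration is irrelevant. Titanium-carbenoid methylenation then gives (3aS,8aR)-3,8,8-trimethyl-4-methylidenedecahydroazulen-3-ol F2. Acylation with methyl chlorooxoacetate gives the methyl oxalate F3, and one equivalent of CsOH gives the caesium oxalate F4. Visible-light photoredox decarboxylation (Ir photocatalyst, blue LED, DME/DMF/H2O) in the presence of 11 should then deliver the tertiary radical to the butenolide and return to the route at 13, which also bypasses step 8.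

Step 10. The acid may protonate the exocyclic methylidene (migration into the ring or addition of methanol) before the pseudo-ester has opened, or the exchange may stall at the lactone. The fallback opens the lactone with base instead and sets out from 15. LiOH in THF/H2O should saponify the pseudo-ester, expel menthoxide and, after careful acidification, leave the lactol acid (3R,4R)-4-Az-5-hydroxyoxolane-3-carboxylic acid F5 (the carboxylate is not enolisable). TMSCHN2 gives the lactol ester methyl (3R,4R)-4-Az-5-hydroxyoxolane-3-carboxylate F6, and PPTS in methanol at room temperature converts the lactol into the methyl acetal, returning at 17.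

Step 12. Facial discrimination in the addition of the trichloromethyl anion may be poor, or the aldehyde may epimerise at C3 before it is trapped. The fallback replaces substrate control by reagent control and sets out from 19 obtained as a mixture of carbinol epimers. Dess–Martin oxidation gives the trichloromethyl ketone 1-[(3R,4R,5S)-4-Az-5-methoxyoxolan-3-yl]-2,2,2-trichloroethan-1-one F7. CBS reduction with the (S)-oxazaborolidine and catecholborane, in which the CCl3 group acts as the large substituent, should return the single (R)-carbinol 19, which re-enters the route at step 13.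

**Further compounds**

F1 | step 7 | (3aR,8aR)-3-hydroxy-3,8,8-trimethyloctahydroazulen-4(1H)-one (C3 epimers) | O=C1CCCC(C)(C)[C@@H]2CCC(C)(O)[C@H]12
F2 | step 7 | (3aS,8aR)-3,8,8-trimethyl-4-methylidenedecahydroazulen-3-ol (C3 epimers) | C=C1CCCC(C)(C)[C@@H]2CCC(C)(O)[C@H]12
F3 | step 7 | methyl (3aS,8aR)-3,8,8-trimethyl-4-methylidenedecahydroazulen-3-yl oxalate | C=C1CCCC(C)(C)[C@@H]2CCC(C)(OC(=O)C(=O)OC)[C@H]12
F4 | step 7 | caesium 2-oxo-2-{[(3aS,8aR)-3,8,8-trimethyl-4-methylidenedecahydroazulen-3-yl]oxy}acetate | C=C1CCCC(C)(C)[C@@H]2CCC(C)(OC(=O)C(=O)[O-])[C@H]12.[Cs+]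
F5 | step 10 | (3R,4R)-5-hydroxy-4-[(3R,3aS,8aR)-3,8,8-trimethyl-4-methylidenedecahydroazulen-3-yl]oxolane-3-carboxylic acid | C=C1CCCC(C)(C)[C@@H]2CC[C@@](C)([C@@H]3C(O)OC[C@@H]3C(=O)O)[C@H]12
F6 | step 10 | methyl (3R,4R)-5-hydroxy-4-[(3R,3aS,8aR)-3,8,8-trimethyl-4-methylidenedecahydroazulen-3-yl]oxolane-3-carboxylate | C=C1CCCC(C)(C)[C@@H]2CC[C@@](C)([C@@H]3C(O)OC[C@@H]3C(=O)OC)[C@H]12
F7 | step 12 | 2,2,2-trichloro-1-{(3R,4R,5S)-5-methoxy-4-[(3R,3aS,8aR)-3,8,8-trimethyl-4-methylidenedecahydroazulen-3-yl]oxolan-3-yl}ethan-1-one | C=C1CCCC(C)(C)[C@@H]2CC[C@@](C)([C@@H]3[C@@H](OC)OC[C@@H]3C(=O)C(Cl)(Cl)Cl)[C@H]12
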